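The azepane ring (N4, C5, C6, C7, C8, C9, C9a) has its oxygen-bearing carbon C8 flanked by C7 and C9 and its nitrogen flanked by C5 and C9a. It is therefore cut at C6–C7 and C9–C9a into a 2-silyloxyvinyl carbene (C7–C8–C9) and a 2-azadiene (C6=C5–N4=C9a). In one operation a chiral dirhodium carbenoid cyclopropanates the azadiene and the strained cis-imino-vinylcyclopropane ring-expands by 2-aza-Cope rearrangement, closing the seven-membered ring and setting C9 and C9a cis. The precursors are an enol-silylated diazo keto ester and a 3-silyloxy-2-azadiene. Lactone, ethyl group, spiro-lactone and, last, the enamine (alkyne hydroamination) follow.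

Key step: step 5

Remarks
- Locants: N4, C5–C9 and C9a form the azepane; C1–C3 complete the pyrroline; C10 bears the ethyl group; C11 is the spiro carbon; C12 (OH), C13 (CH3) and C14 (C=O) complete the spiro-lactone; C18–C21 form the appended lactone.
- Assumption 1: Rh2(R-PTAD)4 is taken to give the (9R,9aS) sense in step 5. Induction with an azadiene is untested, and the mirror-image catalyst would be used if the sense proves opposite.
- Assumption 2: the (11R) spiro centre (C12 anti to the C10 ethyl group) is taken to be the thermodynamically preferred epimer, so acid equilibration in step 23 should deliver it.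

Step 1
Reactants: 1 3-(tert-butyldiphenylsilyloxy)propanal
Product: 3 (E)-N-[3-(tert-butyldiphenylsilyloxy)propylidene]-1-(trimethylsilyloxy)ethenamine (3-silyloxy-2-azadiene), via N-silyl imine 2 (not isolated)
Conditions: LiN(SiMe3)2, THF, −78 to −30 °C; then Et3N, AcCl, Et2O, 0 °C to rt; filtration under argon, used crude
Reagents that add atoms: lithium bis(trimethylsilyl)amide [Li+].C[Si](C)(C)[N-][Si](C)(C)C; acetyl chloride CC(Cl)=O
Why: Peterson-type condensation should give the N-silyl aldimine, and N-acylation followed by base-mediated enol silylation should deliver the E-configured 3-silyloxy-2-azadiene.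

Step 2
Reactants: 4 4-(tert-butoxy)-4-oxobutanoic acid; 5 3-(benzyloxy)-3-oxopropanoic acid
Product: 6 1-benzyl 6-tert-butyl 3-oxohexanedioate
Conditions: 4, carbonyldiimidazole, THF, rt; then 5, MgCl2, Et3N, MeCN, rt to 40 °C; aqueous citric acid
Reagents that add atoms: none
Why: Masamune–Claisen (decarboxylative Claisen) condensation of the acyl imidazolide with the magnesium malonate half-ester should give the β-keto ester without touching the tert-butyl ester.

Step 3
Reactants: 6 1-benzyl 6-tert-butyl 3-oxohexanedioate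
Product: 7 1-benzyl 6-tert-butyl 2-diazo-3-oxohexanedioate
Conditions: 4-acetamidobenzenesulfonyl azide, Et3N, MeCN, 0 °C to rt
Reagents that add atoms: 4-acetamidobenzenesulfonyl azide CC(=O)Nc1ccc(cc1)S(=O)(=O)N=[N+]=[N-]
Why: Regitz diazo transfer to the doubly activated C7 methylene should proceed under mild amine base.

Step 4
Reactants: 7 1-benzyl 6-tert-butyl 2-diazo-3-oxohexanedioate
Product: 8 1-benzyl 6-tert-butyl (Z)-3-(tert-butyldimethylsilyloxy)-2-diazohex-3-enedioate
Conditions: t-BuMe2SiOTf, Et3N, CH2Cl2, 0 °C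
Reagents that add atoms: tert-butyldimethylsilyl trifluoromethanesulfonate CC(C)(C)[Si](C)(C)OS(=O)(=O)C(F)(F)F
Why: Soft enolisation and O-silylation toward C9, the only enolisable position of the diazo ketone, should give the Z-silyl enol ether in which C10 is trans to the diazo carbon.

Step 5
Reactants: 8 1-benzyl 6-tert-butyl (Z)-3-(tert-butyldimethylsilyloxy)-2-diazohex-3-enedioate; 3 3-silyloxy-2-azadiene
Product: 11 benzyl (6R,7S)-6-(2-tert-butoxy-2-oxoethyl)-7-[2-(tert-butyldiphenylsilyloxy)ethyl]-2,5-dioxoazepane-4-carboxylate (C4 epimers and enol), via cyclopropane 9 (not isolated), via dihydroazepine 10 (not isolated)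
Conditions: Rh2(R-PTAD)4 (dirhodium tetrakis[(R)-(1-adamantyl)(phthalimido)acetate], 1 mol %), 3 (2 equiv), slow addition of 8, 2,2-dimethylbutane/PhCF3, −20 °C to rt; then Et3N·3HF, THF, 0 °C
Reagents that add atoms: none
Why: Proposed new method: the donor/acceptor rhodium vinylcarbenoid from 8 should cyclopropanate the electron-rich C5=C6 bond of 3 (forming C6–C7 and, transiently, C5–C7), and the resulting cis-1-imino-2-vinylcyclopropane 9 should undergo a strain-releasing 2-aza-Cope rearrangement that breaks C5–C7 and forms C9–C9a to give dihydroazepine 10, which fluoride unmasks to the lactam β-keto ester 11. The closest known reaction type is the tandem cyclopropanation/Cope rearrangement (formal [4+3] cycloaddition) of silyloxyvinyl diazoacetates with all-carbon dienes, together with separately known aza-divinylcyclopropane rearrangements; it has not been shown with a 2-azadiene. The cyclopropane closes by [2+1] carbene transfer and the seven-membered ring by a [3,3]-sigmatropic ring expansion through a boat transition state, so the net mode is a (4+3) annulation. C9 and C9a are set cis by the boat geometry from the E-imine and the Z-enol ether, and their absolute sense is set by the chiral carboxylate ligands in the cyclopropanation and relayed stereospecifically. The step needs attack at the C=C bond in preference to ylide formation at the imine nitrogen, and concerted rearrangement in preference to zwitterionic closure to five-membered rings; the nucleophilic terminal CH2, the bulk of the carbenoid and a non-polar solvent should secure both.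

Step 6
Reactants: 11 benzyl (6R,7S)-6-(2-tert-butoxy-2-oxoethyl)-7-[2-(tert-butyldiphenylsilyloxy)ethyl]-2,5-dioxoazepane-4-carboxylate
Product: 13 tert-butyl 2-[(6R,7S)-7-[2-(tert-butyldiphenylsilyloxy)ethyl]-2,5-dioxoazepan-6-yl]acetate, via β-keto acid 12 (not isolated)
Conditions: H2 (1 atm), 10% Pd/C, EtOAc, rt; then 40 °C
Reagents that add atoms: none
Why: Hydrogenolysis of the benzyl ester and spontaneous decarboxylation of the β-keto acid under neutral conditions should give the ketone without epimerising C9.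

Step 7
Reactants: 13 tert-butyl 2-[(6R,7S)-7-[2-(tert-butyldiphenylsilyloxy)ethyl]-2,5-dioxoazepan-6-yl]acetate
Product: 14 tert-butyl 2-[(5S,6R,7S)-7-[2-(tert-butyldiphenylsilyloxy)ethyl]-5-hydroxy-2-oxoazepan-6-yl]acetate
Conditions: LiBH(s-Bu)3 (L-Selectride, 2.2 equiv), THF, −78 °C; AcOH quench at −78 °C
Reagents that add atoms: none
Why: Substrate-controlled ketone reduction, with the bulky hydride delivered to the ring face opposite the cis C9 and C9a substituents, should give the (8S)-alcohol, and the tert-butyl ester should resist lactonisation at low temperature.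

Step 8
Reactants: 14 tert-butyl 2-[(5S,6R,7S)-7-[2-(tert-butyldiphenylsilyloxy)ethyl]-5-hydroxy-2-oxoazepan-6-yl]acetate
Product: 15 tert-butyl 2-[(5S,6R,7S)-7-[2-(tert-butyldiphenylsilyloxy)ethyl]-5-(methylsulfonyloxy)-2-oxoazepan-6-yl]acetate
Conditions: MsCl, Et3N, CH2Cl2, 0 °C
Reagents that add atoms: methanesulfonyl chloride CS(Cl)(=O)=O
Why: Sulfonylation of the secondary alcohol should be selective, since the lactam N–H is not nucleophilic enough to compete.

Step 9
Reactants: 15 tert-butyl 2-[(5S,6R,7S)-7-[2-(tert-butyldiphenylsilyloxy)ethyl]-5-(methylsulfonyloxy)-2-oxoazepan-6-yl]acetate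
Product: 17 (8R,9R,9aS)-lactone lactam (γ-lactone O–C8/C9–C10H2–C11(=O) trans-fused to the N4-H azepan-5-one; C9a carries CH2CH2OSi(t-Bu)Ph2), via carboxylic acid 16 (not isolated)
Conditions: CF3CO2H/CH2Cl2 (1:4), 0 °C to rt; concentrate; K2CO3, MeCN, 50 °C
Reagents that add atoms: none
Why: Acidolysis of the tert-butyl ester and 5-exo-tet displacement of the mesylate by the carboxylate (invertive lactonisation) should set (8R) and the trans ring fusion.

Step 10
Reactants: 17 (8R,9R,9aS)-lactone lactam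
Product: 19 (8R,9R,9aS)-N4-(tert-butoxycarbonyl) azepane lactone (C5 now CH2), via secondary amine 18 (not isolated)
Conditions: (CF3SO2)2O, 2-fluoropyridine, CH2Cl2, −78 to 0 °C; NaBH4, MeOH, 0 °C to rt; then (t-BuOCO)2O, Et3N, CH2Cl2, rt
Reagents that add atoms: di-tert-butyl dicarbonate CC(C)(C)OC(=O)OC(=O)OC(C)(C)C
Why: Reductive deoxygenation of the secondary lactam through its imidoyl triflate should leave the less nucleophilic lactone carbonyl untouched, and carbamate formation then masks the amine.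

Step 11
Reactants: 19 (8R,9R,9aS)-N4-(tert-butoxycarbonyl) azepane lactone
Product: 20 (8R,9R,9aS,10S)-10-ethyl lactone
Conditions: LiN(SiMe3)2, THF, −78 °C; EtI, DMPU, −78 to −30 °C
Reagents that add atoms: iodoethane CCI
Why: Alkylation of the lactone lithium enolate should occur on the face anti to the adjacent C9–C9a bond (1,2-induction in a γ-lactone enolate), setting (10S).

Step 12
Reactants: 20 (8R,9R,9aS,10S)-10-ethyl lactone
Product: 22 C11 methyl vinyl ketal (2-methoxy-2-vinyl tetrahydrofuran; anomer mixture), via hemiketal 21 (not isolated)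
Conditions: CH2=CHMgBr, CeCl3, THF, −78 °C; aqueous NH4Cl; then MeOH, HC(OMe)3, pyridinium p-toluenesulfonate, rt
Reagents that add atoms: vinylmagnesium bromide C=C[Mg]Br; methanol CO
Why: Nucleophilic addition of the vinyl organocerium reagent to the lactone should stop at the lactolate, and acid-catalysed ketalisation then fixes C11 as a methyl ketal whose anomeric mixture is of no consequence.

Step 13
Reactants: 22 C11 methyl vinyl ketal
Product: 23 primary alcohol (C9a–CH2CH2OH)
Conditions: Bu4NF, THF, 0 °C to rt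
Reagents that add atoms: none
Why: Fluoride-mediated cleavage of the silyl ether should be clean, since the ketal and the carbamate are inert to it.

Step 14
Reactants: 23 primary alcohol
Product: 24 aldehyde (C9a–CH2CHO)
Conditions: Dess–Martin periodinane, NaHCO3, CH2Cl2, 0 °C to rt
Reagents that add atoms: none
Why: Dess–Martin oxidation should give the aldehyde under buffered, non-epimerising conditions.

Step 15
Reactants: 24 aldehyde
Product: 25 terminal alkyne (C9a–CH2C≡CH)
Conditions: dimethyl (1-diazo-2-oxopropyl)phosphonate, K2CO3, MeOH, 0 °C to rt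
Reagents that add atoms: dimethyl (1-diazo-2-oxopropyl)phosphonate COP(=O)(OC)C(=[N+]=[N-])C(C)=O
Why: Seyferth–Gilbert homologation with the Ohira–Bestmann reagent should convert the aldehyde into the alkyne (C3) under mild carbonate conditions.

Step 16
Reactants: 26 (S)-2-methylbutanedioic acid
Product: 27 (S)-3-methyldihydrofuran-2,5-dione
Conditions: AcCl, reflux
Reagents that add atoms: none
Why: Cyclodehydration of the 1,4-diacid should give the anhydride without touching the stereocentre.

Step 17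
Reactants: 27 (S)-3-methyldihydrofuran-2,5-dione
Product: 28 (S)-4-(ethylsulfanyl)-2-methyl-4-oxobutanoic acid
Conditions: EtSH, Et3N, 4-(dimethylamino)pyridine (cat.), CH2Cl2, −20 °C
Reagents that add atoms: ethanethiol CCS
Why: Nucleophilic acyl substitution by the thiol should occur mainly at the carbonyl remote from the methyl-bearing carbon, for steric reasons.

Step 18
Reactants: 28 (S)-4-(ethylsulfanyl)-2-methyl-4-oxobutanoic acid
Product: 29 methyl (S)-4-(ethylsulfanyl)-2-methyl-4-oxobutanoate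
Conditions: MeI, K2CO3, DMF, rt
Reagents that add atoms: iodomethane CI
Why: SN2 esterification of the carboxylate should proceed without attack on the thioester.

Step 19
Reactants: 25 terminal alkyne; 29 methyl (S)-4-(ethylsulfanyl)-2-methyl-4-oxobutanoate
Product: 30 ynone (C2≡C3–C18(=O)–CH2–C20H(CH3)–CO2Me)
Conditions: PdCl2(dppf) (5 mol %), tri(2-furyl)phosphine, CuI, Et3N/DMF, 50 °C
Reagents that add atoms: none
Why: Palladium/copper-mediated coupling of the thioester with the terminal alkyne (acyl Sonogashira-type ketone synthesis) should give the ynone without a strong base.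

Step 20
Reactants: 30 ynone
Product: 32 (18S,20S)-alkynyl lactone, via hydroxy ester 31 (not isolated)
Conditions: RuCl[(S,S)-TsDPEN](p-cymene) (2 mol %), i-PrOH, rt; then pyridinium p-toluenesulfonate, toluene, 50 °C
Reagents that add atoms: none
Why: Noyori asymmetric transfer hydrogenation of the ynone with the (S,S)-catalyst should give the (18S)-propargylic alcohol by reagent control, and acid-catalysed lactonisation then closes the (18S,20S)-lactone.

Step 21
Reactants: 32 (18S,20S)-alkynyl lactone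
Product: 33 C12 aldehyde (2-formyl-2-methoxy tetrahydrofuran)
Conditions: OsO4 (2 mol %), NaIO4, 2,6-lutidine, dioxane/H2O, rt
Reagents that add atoms: sodium periodate (terminal oxidant and oxygen source) [Na+].[O-]I(=O)(=O)=O
Why: Lemieux–Johnson oxidation should cleave the terminal alkene selectively, since OsO4 dihydroxylates alkenes far faster than alkynes.

Step 22
Reactants: 33 C12 aldehyde; 34 (R)-4-benzyl-3-propanoyloxazolidin-2-one
Product: 35 (12R,13R)-syn-aldol adduct
Conditions: 34, Bu2BOTf, i-Pr2NEt, CH2Cl2, −78 to 0 °C; then 33, −78 to 0 °C; pH 7 buffer, H2O2, MeOH, 0 °C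
Reagents that add atoms: none
Why: Evans syn-aldol reaction through the Z-boron enolate and a Zimmerman–Traxler transition state should set (12R,13R) under auxiliary control, irrespective of the C11 anomer.

Step 23
Reactants: 35 (12R,13R)-syn-aldol adduct
Product: 37 (11R,12R,13R)-spiro-lactone, via hydroxy acid 36 (not isolated)
Conditions: LiOH, H2O2, THF/H2O, 0 °C; Na2SO3; pH 3; then camphorsulfonic acid, 4 Å sieves, CH2Cl2, rt
Reagents that add atoms: hydrogen peroxide (as LiOOH) OO
Why: Peroxide-assisted imide hydrolysis and acid-catalysed spiroketalisation (carboxylic acid capture of the C11 oxocarbenium ion) should give the spiro-lactone, with C11 expected to equilibrate to the (R) epimer.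

Step 24
Reactants: 37 (11R,12R,13R)-spiro-lactone
Product: 38 secondary amine (N4–H)
Conditions: CF3CO2H/CH2Cl2 (1:5), 0 °C; aqueous NaHCO3
Reagents that add atoms: none
Why: Acidolytic removal of the tert-butyl carbamate should be fast enough to spare the spiro-lactone, which can in any case only re-close to its thermodynamic epimer.

Step 25
Reactants: 38 secondary amine
Product: 39 target compound
Conditions: AgOTf (silver trifluoromethanesulfonate, 10 mol %), CH2Cl2, rt, dark; filtration through basic alumina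
Reagents that add atoms: none
Why: Silver-catalysed 5-endo-dig intramolecular hydroamination of the homopropargylic amine should form N4–C3 and place the double bond at C2=C3 by protodemetalation, leaving C18 untouched.

Compound list
1 | 3-(tert-butyldiphenylsilyloxy)propanal | O=CCCO[Si](c1ccccc1)(c1ccccc1)C(C)(C)C | starting material
2 | (E)-3-(tert-butyldiphenylsilyloxy)-N-(trimethylsilyl)propan-1-imine | C[Si](C)(C)/N=C/CCO[Si](c1ccccc1)(c1ccccc1)C(C)(C)C | intermediate
3 | (E)-N-[3-(tert-butyldiphenylsilyloxy)propylidene]-1-(trimethylsilyloxy)ethenamine | C=C(O[Si](C)(C)C)/N=C/CCO[Si](c1ccccc1)(c1ccccc1)C(C)(C)C | intermediate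
4 | 4-(tert-butoxy)-4-oxobutanoic acid | OC(=O)CCC(=O)OC(C)(C)C | starting material
5 | 3-(benzyloxy)-3-oxopropanoic acid | OC(=O)CC(=O)OCc1ccccc1 | starting material
6 | 1-benzyl 6-tert-butyl 3-oxohexanedioate | O=C(OCc1ccccc1)CC(=O)CCC(=O)OC(C)(C)C | intermediate
7 | 1-benzyl 6-tert-butyl 2-diazo-3-oxohexanedioate | O=C(OCc1ccccc1)C(=[N+]=[N-])C(=O)CCC(=O)OC(C)(C)C | intermediate
8 | 1-benzyl 6-tert-butyl (Z)-3-(tert-butyldimethylsilyloxy)-2-diazohex-3-enedioate | O=C(OCc1ccccc1)C(=[N+]=[N-])/C(O[Si](C)(C)C(C)(C)C)=C/CC(=O)OC(C)(C)C | intermediate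
9 | cis-cyclopropane (C5 imino and C7 silyloxyvinyl groups cis; C5–C6–C7 ring) | C[Si](C)(C)O[C@]1(/N=C/CCO[Si](c2ccccc2)(c2ccccc2)C(C)(C)C)C[C@@]1(C(=O)OCc3ccccc3)/C(O[Si](C)(C)C(C)(C)C)=C/CC(=O)OC(C)(C)C | intermediate
10 | benzyl (6R,7S)-6-(2-tert-butoxy-2-oxoethyl)-5-(tert-butyldimethylsilyloxy)-7-[2-(tert-butyldiphenylsilyloxy)ethyl]-2-(trimethylsilyloxy)-6,7-dihydro-3H-azepine-4-carboxylate | O=C(OC(C)(C)C)C[C@@H]1[C@H](CCO[Si](c2ccccc2)(c2ccccc2)C(C)(C)C)N=C(O[Si](C)(C)C)CC(C(=O)OCc2ccccc2)=C1O[Si](C)(C)C(C)(C)C | intermediate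
11 | benzyl (6R,7S)-6-(2-tert-butoxy-2-oxoethyl)-7-[2-(tert-butyldiphenylsilyloxy)ethyl]-2,5-dioxoazepane-4-carboxylate | O=C(OC(C)(C)C)C[C@@H]1[C@H](CCO[Si](c2ccccc2)(c2ccccc2)C(C)(C)C)NC(=O)CC(C(=O)OCc2ccccc2)C1=O | intermediate
12 | (6R,7S)-6-(2-tert-butoxy-2-oxoethyl)-7-[2-(tert-butyldiphenylsilyloxy)ethyl]-2,5-dioxoazepane-4-carboxylic acid | O=C(OC(C)(C)C)C[C@@H]1[C@H](CCO[Si](c2ccccc2)(c2ccccc2)C(C)(C)C)NC(=O)CC(C(O)=O)C1=O | intermediate
13 | tert-butyl 2-[(6R,7S)-7-[2-(tert-butyldiphenylsilyloxy)ethyl]-2,5-dioxoazepan-6-yl]acetate | O=C(OC(C)(C)C)C[C@@H]1[C@H](CCO[Si](c2ccccc2)(c2ccccc2)C(C)(C)C)NC(=O)CCC1=O | intermediate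
14 | tert-butyl 2-[(5S,6R,7S)-7-[2-(tert-butyldiphenylsilyloxy)ethyl]-5-hydroxy-2-oxoazepan-6-yl]acetate | O=C(OC(C)(C)C)C[C@@H]1[C@H](CCO[Si](c2ccccc2)(c2ccccc2)C(C)(C)C)NC(=O)CC[C@@H]1O | intermediate
15 | tert-butyl 2-[(5S,6R,7S)-7-[2-(tert-butyldiphenylsilyloxy)ethyl]-5-(methylsulfonyloxy)-2-oxoazepan-6-yl]acetate | O=C(OC(C)(C)C)C[C@@H]1[C@H](CCO[Si](c2ccccc2)(c2ccccc2)C(C)(C)C)NC(=O)CC[C@@H]1OS(C)(=O)=O | intermediate
16 | 2-[(5S,6R,7S)-7-[2-(tert-butyldiphenylsilyloxy)ethyl]-5-(methylsulfonyloxy)-2-oxoazepan-6-yl]acetic acid | OC(=O)C[C@@H]1[C@H](CCO[Si](c2ccccc2)(c2ccccc2)C(C)(C)C)NC(=O)CC[C@@H]1OS(C)(=O)=O | intermediate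
17 | (8R,9R,9aS)-lactone lactam (trans-fused γ-lactone on azepan-5-one, C9a side chain CH2CH2OSi(t-Bu)Ph2) | O=C1C[C@H]2[C@@H](CCC(=O)N[C@H]2CCO[Si](c3ccccc3)(c3ccccc3)C(C)(C)C)O1 | intermediate
18 | (8R,9R,9aS)-azepane lactone, free N4–H | O=C1C[C@H]2[C@@H](CCCN[C@H]2CCO[Si](c3ccccc3)(c3ccccc3)C(C)(C)C)O1 | intermediate
19 | (8R,9R,9aS)-N4-(tert-butoxycarbonyl) azepane lactone | O=C1C[C@H]2[C@@H](CCCN(C(=O)OC(C)(C)C)[C@H]2CCO[Si](c3ccccc3)(c3ccccc3)C(C)(C)C)O1 | intermediate
20 | (8R,9R,9aS,10S)-10-ethyl N4-(tert-butoxycarbonyl) azepane lactone | CC[C@H]1[C@H]2[C@@H](CCCN(C(=O)OC(C)(C)C)[C@H]2CCO[Si](c3ccccc3)(c3ccccc3)C(C)(C)C)OC1=O | intermediate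
21 | C11 vinyl hemiketal (anomer mixture) | CC[C@H]1[C@H]2[C@@H](CCCN(C(=O)OC(C)(C)C)[C@H]2CCO[Si](c3ccccc3)(c3ccccc3)C(C)(C)C)OC1(O)C=C | intermediate
22 | C11 methyl vinyl ketal (anomer mixture) | CC[C@H]1[C@H]2[C@@H](CCCN(C(=O)OC(C)(C)C)[C@H]2CCO[Si](c3ccccc3)(c3ccccc3)C(C)(C)C)OC1(OC)C=C | intermediate
23 | primary alcohol of 22 (C9a–CH2CH2OH) | CC[C@H]1[C@H]2[C@@H](CCCN(C(=O)OC(C)(C)C)[C@H]2CCO)OC1(OC)C=C | intermediate
24 | aldehyde (C9a–CH2CHO) | CC[C@H]1[C@H]2[C@@H](CCCN(C(=O)OC(C)(C)C)[C@H]2CC=O)OC1(OC)C=C | intermediate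
25 | terminal alkyne (C9a–CH2C≡CH) | CC[C@H]1[C@H]2[C@@H](CCCN(C(=O)OC(C)(C)C)[C@H]2CC#C)OC1(OC)C=C | intermediate
26 | (S)-2-methylbutanedioic acid | OC(=O)C[C@H](C)C(O)=O | starting material
27 | (S)-3-methyldihydrofuran-2,5-dione | C[C@H]1CC(=O)OC1=O | intermediate
28 | (S)-4-(ethylsulfanyl)-2-methyl-4-oxobutanoic acid | CCSC(=O)C[C@H](C)C(O)=O | intermediate
29 | methyl (S)-4-(ethylsulfanyl)-2-methyl-4-oxobutanoate | CCSC(=O)C[C@H](C)C(=O)OC | intermediate
30 | ynone (20S) | CC[C@H]1[C@H]2[C@@H](CCCN(C(=O)OC(C)(C)C)[C@H]2CC#CC(=O)C[C@H](C)C(=O)OC)OC1(OC)C=C | intermediate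
31 | (18S,20S)-propargylic hydroxy ester | CC[C@H]1[C@H]2[C@@H](CCCN(C(=O)OC(C)(C)C)[C@H]2CC#C[C@@H](O)C[C@H](C)C(=O)OC)OC1(OC)C=C | intermediate
32 | (18S,20S)-alkynyl lactone | CC[C@H]1[C@H]2[C@@H](CCCN(C(=O)OC(C)(C)C)[C@H]2CC#C[C@@H]3C[C@H](C)C(=O)O3)OC1(OC)C=C | intermediate
33 | C12 aldehyde (2-formyl-2-methoxy tetrahydrofuran) | CC[C@H]1[C@H]2[C@@H](CCCN(C(=O)OC(C)(C)C)[C@H]2CC#C[C@@H]3C[C@H](C)C(=O)O3)OC1(OC)C=O | intermediate
34 | (R)-4-benzyl-3-propanoyloxazolidin-2-one | CCC(=O)N1[C@H](Cc2ccccc2)COC1=O | starting material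
35 | (12R,13R)-syn-aldol adduct | CC[C@H]1[C@H]2[C@@H](CCCN(C(=O)OC(C)(C)C)[C@H]2CC#C[C@@H]3C[C@H](C)C(=O)O3)OC1(OC)[C@H](O)[C@@H](C)C(=O)N1[C@H](Cc2ccccc2)COC1=O | intermediate
36 | (12R,13R)-hydroxy acid | CC[C@H]1[C@H]2[C@@H](CCCN(C(=O)OC(C)(C)C)[C@H]2CC#C[C@@H]3C[C@H](C)C(=O)O3)OC1(OC)[C@H](O)[C@@H](C)C(O)=O | intermediate
37 | (11R,12R,13R)-spiro-lactone, N4-tert-butoxycarbonyl | CC[C@H]1[C@H]2[C@@H](CCCN(C(=O)OC(C)(C)C)[C@H]2CC#C[C@@H]3C[C@H](C)C(=O)O3)O[C@@]14OC(=O)[C@H](C)[C@H]4O | intermediate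
38 | secondary amine (N4–H) | CC[C@H]1[C@H]2[C@@H](CCCN[C@H]2CC#C[C@@H]3C[C@H](C)C(=O)O3)O[C@@]14OC(=O)[C@H](C)[C@H]4O | intermediate
39 | CNP0272443.1 | CC[C@H]1[C@H]2[C@@H](CCCN3C([C@@H]4C[C@H](C)C(=O)O4)=CC[C@@H]23)O[C@@]12OC(=O)[C@H](C)[C@H]2O | target

Total step count: 25
Longest linear sequence: 21 steps (from 4 through steps 2–15 and 19–25)

Steps most likely to fail

Step 5. The carbenoid may be intercepted by the imine nitrogen, the donor–acceptor cyclopropane may open to a zwitterion and close to five-membered rings, or the asymmetric induction may be poor or of the wrong sense. The fallback uses known chemistry, sets out from 1 and 6 and comes back at 11. Condensation of 1 with 2-methylpropane-2-sulfinamide (the enantiomer that delivers 9aS; Ti(OEt)4) should give the sulfinyl imine (E)-N-[3-(tert-butyldiphenylsilyloxy)propylidene]-2-methylpropane-2-sulfinamide F1. Mannich addition of the dianion of 6 (NaH, then n-BuLi) through its γ-carbon C9 should give the δ-sulfinylamino β-keto ester F2, with C9a controlled by the sulfinyl group and C9 epimers separated if needed. HCl in methanol should remove the sulfinyl group to give the ammonium chloride F3. N-Acylation with bromoacetyl bromide under two-phase carbonate conditions should give the bromoacetamide F4. Intramolecular C-alkylation at C7 (Cs2CO3, MeCN, high dilution, 7-exo-tet) should then close the azepane-2,5-dione 11.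

Step 25. The silver catalyst may ionise or rearrange the propargylic lactone instead of activating the alkyne toward the amine, or the enamine may decompose during catalysis. The fallback sets out from 38 and comes back at 39. Iodine-triggered 5-endo-dig aminocyclisation (I2, NaHCO3, MeCN, 0 °C) should give the 2-iodo enamine F7. Hydrodeiodination (Bu3SnH, Pd(PPh3)4, THF, rt) should then give 39.

Step 9. Elimination of the mesylate toward C7 or C9 may outrun the intramolecular displacement, or the carboxylate may fail to reach the rear face of C8. The fallback sets out from 14 and comes back at 17. Mitsunobu inversion of 14 (4-nitrobenzoic acid, PPh3, diisopropyl azodicarboxylate) should give the (8R)-4-nitrobenzoate F5. Methanolysis (K2CO3, MeOH) should give the (8R)-hydroxy ester F6. Acid (CF3CO2H, CH2Cl2) should then cleave the tert-butyl ester and lactonise with retention to 17.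

Further compounds
F1 | step 5 | (E)-N-[3-(tert-butyldiphenylsilyloxy)propylidene]-2-methylpropane-2-sulfinamide (one enantiomer; the SMILES of F1 and F2 omit the configuration at sulfur) | CC(C)(C)S(=O)/N=C/CCO[Si](c1ccccc1)(c1ccccc1)C(C)(C)C
F2 | step 5 | 1-benzyl 6-tert-butyl (4R)-4-[(1S)-1-(tert-butylsulfinylamino)-3-(tert-butyldiphenylsilyloxy)propyl]-3-oxohexanedioate | CC(C)(C)S(=O)N[C@@H](CCO[Si](c1ccccc1)(c1ccccc1)C(C)(C)C)[C@@H](CC(=O)OC(C)(C)C)C(=O)CC(=O)OCc1ccccc1
F3 | step 5 | ammonium chloride of the desulfinylated amine | [Cl-].[NH3+][C@@H](CCO[Si](c1ccccc1)(c1ccccc1)C(C)(C)C)[C@@H](CC(=O)OC(C)(C)C)C(=O)CC(=O)OCc1ccccc1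
F4 | step 5 | N-bromoacetyl derivative | BrCC(=O)N[C@@H](CCO[Si](c1ccccc1)(c1ccccc1)C(C)(C)C)[C@@H](CC(=O)OC(C)(C)C)C(=O)CC(=O)OCc1ccccc1
F5 | step 9 | tert-butyl 2-[(5R,6R,7S)-7-[2-(tert-butyldiphenylsilyloxy)ethyl]-5-(4-nitrobenzoyloxy)-2-oxoazepan-6-yl]acetate | O=C(OC(C)(C)C)C[C@@H]1[C@H](CCO[Si](c2ccccc2)(c2ccccc2)C(C)(C)C)NC(=O)CC[C@H]1OC(=O)c2ccc(cc2)[N+](=O)[O-]
F6 | step 9 | tert-butyl 2-[(5R,6R,7S)-7-[2-(tert-butyldiphenylsilyloxy)ethyl]-5-hydroxy-2-oxoazepan-6-yl]acetate | O=C(OC(C)(C)C)C[C@@H]1[C@H](CCO[Si](c2ccccc2)(c2ccccc2)C(C)(C)C)NC(=O)CC[C@H]1O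
F7 | step 25 | 2-iodo derivative of the target (iodine on C2 of the enamine) | CC[C@H]1[C@H]2[C@@H](CCCN3C([C@@H]4C[C@H](C)C(=O)O4)=C(I)C[C@@H]23)O[C@@]12OC(=O)[C@H](C)[C@H]2O
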